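A direct plan would build the imidazole by a münchnone cycloaddition. N-(4-methoxybenzyl)-N-(1-tosylindole-3-carbonyl)glycine A1 would be dehydrated with a carbodiimide to the münchnone A3, which would add to the N-tosyl aldimine A2 of 6-bromo-1-tosylindole-3-carbaldehyde and lose CO2 and sulfinate to give the fully protected imidazole A4; hot acid and then hot hydroxide would remove the 4-methoxybenzyl and the two tosyl groups.
Its weakest points would be:
- the cycloaddition itself: the C4-unsubstituted münchnone A3 is prone to self-acylation and dimerisation, the orientation of dipole and imine is not enforced, and the method needs an N-substituent on the imidazole that the target does not have;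
- the run-up to A1 and A2: seven operations (glycine alkylation, two N-tosylations, acyl chloride, amide, ester cleavage, imine) that form no bond of the bis(indolyl)imidazole skeleton;
- the late deprotection of A4: a benzyl cation set free in hot acid next to two indoles and an electron-rich imidazole, then hot hydroxide on the finished alkaloid, two steps that only remove what the key step required.

**Retrosynthetic overview**
Feature used: the imidazole of the target is N-unsubstituted, so its C4 (6-bromoindol-3-yl) and C5 (H) positions are tautomerically equivalent and the ring can be cut into C2, the C4–C5 pair and two ammonia nitrogens.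
Key disconnection: all four C–N bonds of the imidazole (C5–N1, N1–C2, C2–N3, N3–C4) in a three-component Debus–Radziszewski condensation of (6-bromoindol-3-yl)glyoxal 3, indole-3-carbaldehyde 4 and ammonia; C4–C5 comes ready-made in 3.
3 derives from 6-bromoindole 1 by C3–H acylation with oxalyl chloride and reduction of the acyl chloride 2.
Ring order: both indoles are bought, and the imidazole is the only ring formed, closed last at N3–C4 on unprotected material.
No münchnone, no N-substituent and no protecting group are needed, so the run-up is two steps and nothing has to be removed at the end.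

Key step: step 3

Remark on the chemistry: the ketoaldehyde 3 is written in its free form; it may be isolated as its hydrate, which should enter step 3 in the same way.

Step 1
Reactants: 1 6-bromo-1H-indole
Product: 2 2-(6-bromo-1H-indol-3-yl)-2-oxoacetyl chloride
Conditions: (COCl)2 (1.3 equiv), Et2O, 0 °C → rt; precipitate filtered under N2, washed with Et2O and used at once
Reagents that add atoms: oxalyl chloride, O=C(Cl)C(=O)Cl
Why: Uncatalysed Friedel–Crafts acylation of the free (NH)-indole by oxalyl chloride at C3, its most nucleophilic carbon (the first stage of the Speeter–Anthony sequence), in which the 6-bromo substituent deactivates only mildly and the 3-glyoxylyl product is too electron-poor to be acylated again.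

Step 2
Reactants: 2 2-(6-bromo-1H-indol-3-yl)-2-oxoacetyl chloride
Product: 3 2-(6-bromo-1H-indol-3-yl)-2-oxoacetaldehyde
Conditions: Bu3SnH (1.05 equiv), EtOAc, 0 °C → rt, no initiator, dark; product precipitated with hexane
Reagents that add atoms: none
Why: Reduction of an acyl chloride to the aldehyde by tributyltin hydride, which should deliver one hydride to the very electrophilic α-keto acyl chloride and stop there, since neither the new aldehyde nor the vinylogous-amide ketone is reduced without a catalyst, while the low temperature and the absence of an initiator should leave the aryl bromide alone.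

Step 3
Reactants: 3 2-(6-bromo-1H-indol-3-yl)-2-oxoacetaldehyde; 4 1H-indole-3-carbaldehyde
Product: 7 nortopsentin C, via open-chain aminal 5 (not isolated), via 2H-imidazole 6 (not isolated)
Conditions: 4 (3 equiv), NH4OAc (10 equiv), MeOH, 50 °C, 1 h; then 3 in THF added by syringe pump over 12 h at 50 °C; aq. NaHCO3, EtOAc
Reagents that add atoms: ammonium acetate, CC(=O)[O-].[NH4+]
Why: Debus–Radziszewski imidazole synthesis in its arylglyoxal/aldehyde/ammonium acetate form, the reaction type used for 2,4(5)-diarylimidazoles and the one that turns indol-3-ylglyoxals and ammonia into the topsentin skeleton. Ammonia condenses with the formyl carbon of 3 (C5–N1) and with the aldehyde 4 (C2–N3), the nitrogen of the resulting α-imino ketone adds to the aldimine carbon (N1–C2) to give the open-chain aminal 5, and the amino group of 5 closes on the ketone carbon (N3–C4, 5-exo-trig); loss of water gives the 2H-imidazole 6, and a 1,5-hydrogen shift from C2 to nitrogen aromatises it to 7. All four C–N bonds of the ring are thus formed in one flask around the ready-made C4–C5 bond, and no stereocentre survives, because the sp3 carbon of 5 and 6 becomes C2 of the aromatic ring. As N1 stays unsubstituted, the 2,4- and 2,5-patterns are tautomers and there is no regiochemistry to control. The selectivity that is needed is chemoselectivity between the two aldehydes: the formyl group of 3 is far more electrophilic than that of the vinylogous formamide 4 and could itself act as the one-carbon component to give a 2-acyl imidazole, but this pathway is second order in 3, so an excess of 4 pre-equilibrated with ammonium acetate and slow addition of 3 should hold it back. Both indoles are blocked and acyl-deactivated at C3, so neither should add to the glyoxal, and the aryl bromide meets neither a metal nor a strong base.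

**Compound list**
1 | 6-bromo-1H-indole | Brc1ccc2cc[nH]c2c1 | starting material
2 | 2-(6-bromo-1H-indol-3-yl)-2-oxoacetyl chloride | O=C(Cl)C(=O)c1c[nH]c2cc(Br)ccc12 | intermediate
3 | 2-(6-bromo-1H-indol-3-yl)-2-oxoacetaldehyde, (6-bromoindol-3-yl)glyoxal | O=CC(=O)c1c[nH]c2cc(Br)ccc12 | intermediate
4 | 1H-indole-3-carbaldehyde | O=Cc1c[nH]c2ccccc12 | starting material
5 | open-chain aminal: 2-{[amino(1H-indol-3-yl)methyl]imino}-1-(6-bromo-1H-indol-3-yl)ethanone (racemic, imine geometry not defined, transient) | NC(N=CC(=O)c1c[nH]c2cc(Br)ccc12)c1c[nH]c2ccccc12 | intermediate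
6 | 4-(6-bromo-1H-indol-3-yl)-2-(1H-indol-3-yl)-2H-imidazole (racemic, the sp3 centre at C2 is lost on aromatisation) | Brc1ccc2c(C3=NC(c4c[nH]c5ccccc45)N=C3)c[nH]c2c1 | intermediate
7 | nortopsentin C, 4-(6-bromo-1H-indol-3-yl)-2-(1H-indol-3-yl)-1H-imidazole | Brc1ccc2c(-c3c[nH]c(-c4c[nH]c5ccccc45)n3)c[nH]c2c1 | target

Total step count: 3. Longest linear sequence: 3 steps (1 → 2 → 3 → 7).

**Steps most likely to fail**

Step 3 (key step): the formyl group of 3 may out-compete that of 4 as the one-carbon component, so that 3 condenses with itself to a 2-acyl imidazole, or the aldimine of the vinylogous formamide 4 may form too slowly. The fallback sets out from 1 and comes back to the route at 7; it brings in C2 and both nitrogen atoms as an amidine. Friedel–Crafts acylation of 1 with chloroacetyl chloride (Et2AlCl, CH2Cl2, 0 °C) would give 1-(6-bromo-1H-indol-3-yl)-2-chloroethanone F1. Purchased indole-3-carbonitrile would be taken through the Pinner sequence, first to ethyl 1H-indole-3-carboximidate F2 (HCl, EtOH, 0 °C) and then to 1H-indole-3-carboximidamide F3 (NH3, EtOH). N-Alkylation of F3 by F1 and cyclodehydration (KHCO3, THF/H2O, reflux) would then give 7.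

Step 2: the tin hydride may over-reduce the new aldehyde, an acyl radical may lose CO on the way to the aldehyde, or a tin radical chain may remove the bromine. The fallback sets out from 1 and comes back at 3; it reaches the ketoaldehyde by oxidation instead of reduction. C3-Acetylation of 1 (AcCl, Et2AlCl, CH2Cl2, 0 °C) would give 1-(6-bromo-1H-indol-3-yl)ethanone F4, and Riley oxidation of the methyl ketone (SeO2, dioxane/H2O, 90 °C) would give 3.

Step 1: the acyl chloride may hydrolyse to the glyoxylic acid during filtration, or carry hydrogen chloride and oxalyl chloride into the reduction. The fallback sets out from 1 and comes back at 3. The crude suspension of 2 would be quenched in the flask with MeNHOMe·HCl and pyridine to give the shelf-stable Weinreb amide 2-(6-bromo-1H-indol-3-yl)-N-methoxy-N-methyl-2-oxoacetamide F5. Reduction of F5 (LiAlH4, 2.2 equiv, THF, −40 °C; aq. KHSO4) should stop at the chelated tetrahedral intermediate and release 3 on work-up; the indolide formed by the first hydride equivalent should shield the ketone as a vinylogous amide anion.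

**Further compounds**
F1 | step 3 | 1-(6-bromo-1H-indol-3-yl)-2-chloroethanone | O=C(CCl)c1c[nH]c2cc(Br)ccc12
F2 | step 3 | ethyl 1H-indole-3-carboximidate | CCOC(=N)c1c[nH]c2ccccc12
F3 | step 3 | 1H-indole-3-carboximidamide | N=C(N)c1c[nH]c2ccccc12
F4 | step 2 | 1-(6-bromo-1H-indol-3-yl)ethanone | CC(=O)c1c[nH]c2cc(Br)ccc12
F5 | step 1 | 2-(6-bromo-1H-indol-3-yl)-N-methoxy-N-methyl-2-oxoacetamide | CON(C)C(=O)C(=O)c1c[nH]c2cc(Br)ccc12
A1 | direct plan | N-(4-methoxybenzyl)-N-(1-tosylindole-3-carbonyl)glycine | O=C(O)CN(Cc1ccc(OC)cc1)C(=O)c1cn(S(=O)(=O)c2ccc(C)cc2)c2ccccc12
A2 | direct plan | (E)-N-[(6-bromo-1-tosylindol-3-yl)methylidene]-4-methylbenzenesulfonamide | Cc1ccc(cc1)S(=O)(=O)/N=C/c1cn(S(=O)(=O)c2ccc(C)cc2)c2cc(Br)ccc12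
A3 | direct plan | 3-(4-methoxybenzyl)-2-(1-tosylindol-3-yl)-1,3-oxazol-3-ium-5-olate (münchnone) | [O-]c1c[n+](Cc2ccc(OC)cc2)c(-c2cn(S(=O)(=O)c3ccc(C)cc3)c3ccccc23)o1
A4 | direct plan | 1-(4-methoxybenzyl)-2-(1-tosylindol-3-yl)-4-(6-bromo-1-tosylindol-3-yl)imidazole | COc1ccc(Cn2cc(-c3cn(S(=O)(=O)c4ccc(C)cc4)c4cc(Br)ccc34)nc2-c2cn(S(=O)(=O)c3ccc(C)cc3)c3ccccc23)cc1
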